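The benzene ring of the phthalide is cut at C7–C7a and C3a–C4. The feature exploited is the contiguous O4/O5/O6 triad on that ring, with only O4–H free, flanked by C7–H and the lactone-fused carbons C3a/C7a. One palladium-catalysed operation couples a squarate-derived 4-chlorocyclobutenone with 3-stannylbutenolide. The coupled cyclobutenone opens to a dienylketene and recloses as the phenol, so the arene, its fusion to the intact lactone and all three differentiated oxygens arise together. The precursor is a racemic cyclobutenone bearing the hydrated farnesyl chain (tertiary hydroxyl as triethylsilyl ether) as the C2 enol ether, methoxy at C3 and chlorine at C4.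

Key step: step 12

Remark: the target has no stereocentre, so only the two E alkenes taken from (2E,6E)-farnesol must be preserved, and every single-centre intermediate is racemic with its centre erased later. Phthalide numbering is C1 (C=O), O2, C3 (CH2), C3a, C4–C7, C7a. R = (2E,6E)-3,7,11-trimethyl-11-(triethylsilyloxy)dodeca-2,6-dien-1-yl.

Step 1
Reactants: 1 (2E,6E)-farnesol
Product: 2 (2E,6E)-farnesyl acetate
Conditions: Ac2O, pyridine, DMAP (cat.), CH2Cl2, 0 °C to rt
Reagents that add atoms: acetic anhydride CC(=O)OC(C)=O
Why: Routine O-acetylation (nucleophilic acyl substitution with DMAP catalysis) that masks the primary hydroxyl and makes C2=C3 the least electron-rich of the three alkenes.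

Step 2
Reactants: 2 (2E,6E)-farnesyl acetate
Product: 3 racemic (2E,6E)-10-bromo-11-hydroxy-3,7,11-trimethyldodeca-2,6-dienyl acetate
Conditions: NBS (1.05 equiv), THF/H2O, 0 °C
Reagents that add atoms: N-bromosuccinimide O=C1CCC(=O)N1Br; water O
Why: Terminal-selective bromohydrin formation of a polyprenyl acetate in aqueous medium (bromonium formation, Markovnikov opening by water), in which the exposed and most electron-rich C10=C11 alkene reacts first and water attacks tertiary C11, while the new C10 centre is racemic and is erased in step 3.

Step 3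
Reactants: 3 racemic bromohydrin acetate
Product: 4 (2E,6E)-11-hydroxy-3,7,11-trimethyldodeca-2,6-dienyl acetate
Conditions: Bu3SnH, AIBN (cat.), toluene, 80 °C
Reagents that add atoms: none
Why: Radical-chain hydrodebromination, in which the secondary C10 radical takes hydrogen from the tin hydride faster than it could add to C6=C7 (only disfavoured 4-exo or 5-endo modes exist) and the acetate, hydroxyl and alkenes are inert.

Step 4
Reactants: 4 hydroxy acetate
Product: 5 (2E,6E)-3,7,11-trimethyl-11-(triethylsilyloxy)dodeca-2,6-dienyl acetate (RO-acetyl)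
Conditions: TESOTf, 2,6-lutidine, CH2Cl2, −78 to 0 °C
Reagents that add atoms: triethylsilyl triflate CC[Si](CC)(CC)OS(=O)(=O)C(F)(F)F
Why: Silylation of a hindered tertiary alcohol with a silyl triflate and a non-nucleophilic base, conditions that leave the allylic acetate and the alkenes untouched.

Step 5
Reactants: 5 silyl ether acetate
Product: 6 chain alcohol ROH, (2E,6E)-3,7,11-trimethyl-11-(triethylsilyloxy)dodeca-2,6-dien-1-ol
Conditions: K2CO3 (0.2 equiv), MeOH, 0 °C to rt
Reagents that add atoms: none
Why: Base-catalysed methanolysis (transesterification) of the acetate, which leaves the hindered tertiary silyl ether and the alkene geometry intact.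

Step 6
Reactants: 7 dimethyl squarate; 6 chain alcohol ROH (2.2 equiv)
Product: 9 3,4-bis(RO)cyclobut-3-ene-1,2-dione, via mixed methyl R squarate 8 (not isolated)
Conditions: n-BuLi (0.1 equiv, on 6), THF/toluene, activated 5 Å MS, 0 °C to rt; neutral work-up, Et3N-deactivated SiO2
Reagents that add atoms: none
Why: Twofold vinylogous transesterification by alkoxide addition–elimination at the two alkoxy-bearing ring carbons, pulled to the diester by uptake of methanol in the sieves under halide-free and acid-free conditions that do not ionise the allylic esters, with surplus 6 recovered.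

Step 7
Reactants: 9 bis(RO) squarate
Product: 10 racemic 4-hydroxy-2,3-bis(RO)cyclobut-2-en-1-one
Conditions: LiAlH(OtBu)3 (1.1 equiv), THF, −78 to −20 °C; aq. potassium sodium tartrate
Reagents that add atoms: none
Why: Selective 1,2-reduction of one squarate carbonyl by a bulky, mild hydride, where the two carbonyls of 9 are equivalent so that one constitutional isomer results, the remaining carbonyl is a deactivated vinylogous ester that resists further reduction, and the new C4 centre is racemic and later becomes planar C7.

Step 8
Reactants: 10 racemic 4-hydroxy-2,3-bis(RO)cyclobutenone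
Product: 11 racemic 4-hydroxy-3-methoxy-2-(RO)cyclobut-2-en-1-one
Conditions: NaOMe (0.1 equiv), MeOH/THF, 0 °C; solid NH4Cl quench
Reagents that add atoms: methanol CO
Why: Vinylogous transesterification (conjugate addition–elimination) in which only C3 is the β-carbon of the enone, so only its alkoxy group is replaced while the C2 enol ether is inert, the excess of methanol drives the equilibrium, C4 cannot enolise (that would need a cyclobutadiene-like enolate) so carbonyl and carbinol cannot swap places, and liberated 6 returns to step 6.

Step 9
Reactants: 11 racemic 4-hydroxy-3-methoxy-2-(RO)cyclobutenone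
Product: 12 racemic 4-chloro-3-methoxy-2-(RO)cyclobut-2-en-1-one
Conditions: PPh3, Cl3CC(O)CCl3, CH2Cl2, −30 to 0 °C; used at once
Reagents that add atoms: hexachloroacetone ClC(Cl)(Cl)C(=O)C(Cl)(Cl)Cl
Why: Appel-type deoxychlorination under neutral, cold and weakly polar conditions, in which chloride displaces the phosphorus-activated oxygen in SN2 fashion at a carbon activated by both the carbonyl and the alkene, so that no free cation forms that could shed the allylic chain, and the silyl ether and alkenes are inert.

Step 10
Reactants: 13 furan-2(5H)-one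
Product: 15 3-bromofuran-2(5H)-one, via trans-3,4-dibromobutyrolactone 14 (not isolated)
Conditions: Br2, Et2O, reflux; then Et3N, 0 °C to rt
Reagents that add atoms: bromine BrBr
Why: Anti addition of bromine to the butenolide alkene followed by base-induced dehydrobromination (E1cB-like), in which the acidic C3–H is removed and the C4 bromide leaves, so that bromine stays at C3.

Step 11
Reactants: 15 3-bromofuran-2(5H)-one; 16 hexabutylditin (1.3 equiv)
Product: 17 3-(tributylstannyl)furan-2(5H)-one
Conditions: Pd(PPh3)4 (5 mol%), toluene, 90 °C
Reagents that add atoms: none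
Why: Palladium-catalysed stannylation of an alkenyl bromide with a distannane (oxidative addition, Sn–Sn transmetalation, reductive elimination), with the excess of 16 holding back Stille homocoupling of 17 with unreacted 15.

Step 12
Reactants: 12 racemic 4-chloro-3-methoxy-2-(RO)cyclobut-2-en-1-one; 17 3-(tributylstannyl)furan-2(5H)-one (1.2 equiv)
Product: 21 4-hydroxy-6-methoxy-5-(RO)isobenzofuran-1(3H)-one (triethylsilyl ether of the target), via 4-(furanon-3-yl)cyclobutenone 18 (not isolated), via dienylketene 19 (not isolated), via cyclohexadienone 20 (not isolated)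
Conditions: PdCl2(PhCN)2 (5 mol%), tri(2-furyl)phosphine (10 mol%), CuI (10 mol%), degassed 1,4-dioxane, 45–50 °C
Reagents that add atoms: none
Why: Zerovalent palladium, formed in the flask from PdCl2(PhCN)2 and the stannane, adds oxidatively to the activated allylic C4–Cl bond of 12, transfer of butenolide C3 from tin is eased by the weakly donating furylphosphine and by CuI, and reductive elimination at the less substituted end of the η3-cyclobutenyl ligand gives 18 (new C7–C7a bond). Conrotatory 4π opening of the strained ring cleaves C1–C4 reversibly, so only the isomer 19 with the furanonyl group turned inward is drained, by a disrotatory 6π electrocyclisation (all-carbon six-membered closure) that joins the ketene carbon to the butenolide β-carbon (new C3a–C4 bond) to give 20, which enolises to phenol 21. This is the known Stille coupling and ring expansion of 4-chlorocyclobutenones with alkenylstannanes to phenols, used here on a new pair of partners. No stereocentre survives, since the racemic centre of 12 becomes C7–H, the transient C3a–H centre of 20 is lost on tautomerisation, and both E alkenes of the chain are spectators. Regiochemistry follows from connectivity alone (carbonyl carbon to C4–OH, C2 to C5–OR, C3 to C6–OMe, chlorinated carbon to C7–H, stannylated carbon to C7a), and CuI is known to favour ipso over cine coupling of α-stannyl enoates. The step needs the C–Cl bond to react before the allyl enol ether C–O bond, which should be secured by the much higher reactivity of the α-keto allylic chloride, the slowly ionising trisubstituted chain alkene, the absence of an external nucleophile and a bath temperature at which sigmatropic shift of the chain is slow.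

Step 13
Reactants: 21 triethylsilyl ether of the target
Product: 22 farnesylemefuranone E
Conditions: HF·pyridine, pyridine, THF, 0 °C to rt
Reagents that add atoms: none
Why: Fluoride-mediated cleavage of the silyl ether (desilylation), buffered by pyridine so that the aryl allyl ether, the tertiary carbinol, the phenol and the lactone are not disturbed.

Compound list
1 | (2E,6E)-farnesol | OC/C=C(\C)CC/C=C(\C)CCC=C(C)C | starting material
2 | (2E,6E)-farnesyl acetate | CC(=O)OC/C=C(\C)CC/C=C(\C)CCC=C(C)C | intermediate
3 | racemic (2E,6E)-10-bromo-11-hydroxy-3,7,11-trimethyldodeca-2,6-dienyl acetate | CC(=O)OC/C=C(\C)CC/C=C(\C)CCC(Br)C(C)(C)O | intermediate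
4 | (2E,6E)-11-hydroxy-3,7,11-trimethyldodeca-2,6-dienyl acetate | CC(=O)OC/C=C(\C)CC/C=C(\C)CCCC(C)(C)O | intermediate
5 | (2E,6E)-3,7,11-trimethyl-11-(triethylsilyloxy)dodeca-2,6-dienyl acetate | CC(=O)OC/C=C(\C)CC/C=C(\C)CCCC(C)(C)O[Si](CC)(CC)CC | intermediate
6 | (2E,6E)-3,7,11-trimethyl-11-(triethylsilyloxy)dodeca-2,6-dien-1-ol (ROH) | OC/C=C(\C)CC/C=C(\C)CCCC(C)(C)O[Si](CC)(CC)CC | intermediate
7 | dimethyl squarate | COC1=C(OC)C(=O)C1=O | starting material
8 | 3-methoxy-4-(RO)cyclobut-3-ene-1,2-dione (mixed squarate, not isolated) | COC1=C(OC/C=C(\C)CC/C=C(\C)CCCC(C)(C)O[Si](CC)(CC)CC)C(=O)C1=O | intermediate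
9 | 3,4-bis(RO)cyclobut-3-ene-1,2-dione | O=C1C(=O)C(OC/C=C(\C)CC/C=C(\C)CCCC(C)(C)O[Si](CC)(CC)CC)=C1OC/C=C(\C)CC/C=C(\C)CCCC(C)(C)O[Si](CC)(CC)CC | intermediate
10 | racemic 4-hydroxy-2,3-bis(RO)cyclobut-2-en-1-one | O=C1C(OC/C=C(\C)CC/C=C(\C)CCCC(C)(C)O[Si](CC)(CC)CC)=C(OC/C=C(\C)CC/C=C(\C)CCCC(C)(C)O[Si](CC)(CC)CC)C1O | intermediate
11 | racemic 4-hydroxy-3-methoxy-2-(RO)cyclobut-2-en-1-one | O=C1C(OC/C=C(\C)CC/C=C(\C)CCCC(C)(C)O[Si](CC)(CC)CC)=C(OC)C1O | intermediate
12 | racemic 4-chloro-3-methoxy-2-(RO)cyclobut-2-en-1-one | O=C1C(OC/C=C(\C)CC/C=C(\C)CCCC(C)(C)O[Si](CC)(CC)CC)=C(OC)C1Cl | intermediate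
13 | furan-2(5H)-one | O=C1OCC=C1 | starting material
14 | racemic trans-3,4-dibromodihydrofuran-2(3H)-one (one enantiomer drawn, not isolated) | O=C1OC[C@@H](Br)[C@@H]1Br | intermediate
15 | 3-bromofuran-2(5H)-one | O=C1OCC=C1Br | intermediate
16 | hexabutylditin | CCCC[Sn](CCCC)(CCCC)[Sn](CCCC)(CCCC)CCCC | starting material
17 | 3-(tributylstannyl)furan-2(5H)-one | O=C1OCC=C1[Sn](CCCC)(CCCC)CCCC | intermediate
18 | racemic 3-methoxy-4-(2-oxo-2,5-dihydrofuran-3-yl)-2-(RO)cyclobut-2-en-1-one (not isolated) | O=C1C(OC/C=C(\C)CC/C=C(\C)CCCC(C)(C)O[Si](CC)(CC)CC)=C(OC)C1C2=CCOC2=O | intermediate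
19 | dienylketene, 3-methoxy-4-(2-oxo-2,5-dihydrofuran-3-yl)-2-(RO)buta-1,3-dien-1-one with the furanonyl group cis to the ketene-bearing carbon (not isolated) | O=C=C(OC/C=C(\C)CC/C=C(\C)CCCC(C)(C)O[Si](CC)(CC)CC)/C(OC)=C\C1=CCOC1=O | intermediate
20 | racemic 6-methoxy-5-(RO)-3,3a-dihydroisobenzofuran-1,4-dione (cyclohexadienone tautomer of 21, not isolated) | O=C1C(OC/C=C(\C)CC/C=C(\C)CCCC(C)(C)O[Si](CC)(CC)CC)=C(OC)C=C2C(=O)OCC12 | intermediate
21 | 4-hydroxy-6-methoxy-5-(RO)isobenzofuran-1(3H)-one | COc1cc2c(c(O)c1OC/C=C(\C)CC/C=C(\C)CCCC(C)(C)O[Si](CC)(CC)CC)COC2=O | intermediate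
22 | farnesylemefuranone E, 4-hydroxy-5-[(2E,6E)-11-hydroxy-3,7,11-trimethyldodeca-2,6-dienyloxy]-6-methoxyisobenzofuran-1(3H)-one | COc1cc2c(c(O)c1OC/C=C(\C)CC/C=C(\C)CCCC(C)(C)O)COC2=O | target

Total step count: 13. Longest linear sequence: 11 (steps 1–9, 12, 13).

Steps most likely to fail

Step 12.
- **What may go wrong:**
  - Zerovalent palladium may ionise the allylic C–O bond of the enol ether or of the product aryl ether, with loss or migration of the chain.
  - The transient ketene may be captured by the nearby C2'=C3' chain alkene, or the chain may undergo sigmatropic shift.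
  - Tin-to-palladium transfer from the hindered α-stannyl lactone may be so slow that the chloride decays first.
- **Fallback (sets out from 7, 6 and 17, comes back at 21):** the chain is attached only after the arene exists, so no allyl ether meets palladium or a ketene. Compound 7 is reduced with LiAlH(OtBu)3 to racemic 4-hydroxy-2,3-dimethoxycyclobut-2-en-1-one F1. This is chlorinated as in step 9 to racemic 4-chloro-2,3-dimethoxycyclobut-2-en-1-one F2. Coupling of F2 with 17 under the conditions of step 12 should give 4-hydroxy-5,6-dimethoxyisobenzofuran-1(3H)-one F3. BCl3 in CH2Cl2 binds the C4 phenol and cleaves the neighbouring, doubly flanked C5 methyl ether to give 4,5-dihydroxy-6-methoxyisobenzofuran-1(3H)-one F4. Alcohol 6 is converted with PPh3 and CBr4 into (2E,6E)-1-bromo-3,7,11-trimethyl-11-(triethylsilyloxy)dodeca-2,6-diene F5. F4 is then alkylated with F5 and one equivalent of K2CO3 in DMF at the more acidic O5–H, which lies para to the ring carbon carrying the lactone carbonyl, to give 21.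

Step 9.
- **What may go wrong:** the activated carbinol may ionise to a cation stabilised by the C2 oxygen, after which chloride removes the allylic chain and the ring collapses to a cyclobutenedione. The same decay may occur on storage of the chloride.
- **Fallback (sets out from 11, comes back at 21):** the chloride is bypassed. Compound 11 is acetylated under non-ionising basic conditions (Ac2O, pyridine, DMAP) to racemic 4-acetoxy-3-methoxy-2-(RO)cyclobut-2-en-1-one F6, a storable ester. F6 is coupled with 17 under the conditions known for allylic acetates and organostannanes (Pd2(dba)3, tri(2-furyl)phosphine, LiCl, DMF, rt to 50 °C). Oxidative addition in the presence of chloride should lead to the same cyclobutenylpalladium chloride that 12 would give, and the ring-opening and ring-closing sequence then runs on to 21.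

Step 8.
- **What may go wrong:** the exchange may stay incomplete, or the base may trigger ring opening of the hydroxycyclobutenone before exchange is finished.
- **Fallback (sets out from 7 and 6, comes back at 11):** regiochemistry is settled by separation instead of exchange. Mixed squarate 8 is made on purpose from 7 with one equivalent of 6 under the conditions of step 6 and is isolated. Its reduction with LiAlH(OtBu)3 as in step 7 should give both regioisomeric carbinols: 11 and racemic 4-hydroxy-2-methoxy-3-(RO)cyclobut-2-en-1-one F7. The bulky hydride should lean toward the carbonyl next to the smaller methoxy-bearing carbon, which leads to 11. Chromatography on deactivated silica delivers 11.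

Further compounds
F1 | step 12 | racemic 4-hydroxy-2,3-dimethoxycyclobut-2-en-1-one | COC1=C(OC)C(=O)C1O
F2 | step 12 | racemic 4-chloro-2,3-dimethoxycyclobut-2-en-1-one | COC1=C(OC)C(=O)C1Cl
F3 | step 12 | 4-hydroxy-5,6-dimethoxyisobenzofuran-1(3H)-one | COc1cc2c(c(O)c1OC)COC2=O
F4 | step 12 | 4,5-dihydroxy-6-methoxyisobenzofuran-1(3H)-one | COc1cc2c(c(O)c1O)COC2=O
F5 | step 12 | (2E,6E)-1-bromo-3,7,11-trimethyl-11-(triethylsilyloxy)dodeca-2,6-diene | BrC/C=C(\C)CC/C=C(\C)CCCC(C)(C)O[Si](CC)(CC)CC
F6 | step 9 | racemic 4-acetoxy-3-methoxy-2-(RO)cyclobut-2-en-1-one | O=C1C(OC/C=C(\C)CC/C=C(\C)CCCC(C)(C)O[Si](CC)(CC)CC)=C(OC)C1OC(C)=O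
F7 | step 8 | racemic 4-hydroxy-2-methoxy-3-(RO)cyclobut-2-en-1-one | O=C1C(OC)=C(OC/C=C(\C)CC/C=C(\C)CCCC(C)(C)O[Si](CC)(CC)CC)C1O
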